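**Plan**
- Cuts (retrosynthetic order): the lactone C15–O bond; the C10–Br/C11–OH and C14–Br/C15–O pairs back to two olefins; the C3 methylene back to a ketone with an ester on C2; then C4–C5 and C2–C7 of the cyclohexane. This leaves an arene-bound acetoacetate and a farnesol-derived C5–C15 chain.
- Enabling feature: in ring C2–C7 the bromine-bearing C6 lies between the CH2 carbon C5 and the quaternary C7, a 2-bromo-1,3-diyl whose bromine can bridge to either neighbour. It faces C4–C3–C2, the two α-carbons of a masked ketone. The three Br–C–C–X pairs map onto the three olefins of (2E,6E)-farnesol.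
- Forward: arene 1 → bis(silyloxy)diene 7; farnesol → iodo bromo trifluoroacetate 12; a silver-triggered [3+3] annulation joins them and closes the cyclohexanone. Then decarboxylation, methylenation, ester cleavage, twofold epoxidation and bromide opening, macrolactonization (16-membered ring), desilylation.
- Stereochemistry: C6/C7 from Sharpless epoxidation (D-tartrate), carried through invertive bromide opening and two bromonium relays; C2 by protonation and equilibration after decarboxylation; C10/C11/C14 from Shi epoxidation with the L-fructose-derived ketone and invertive bromide opening.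

Key step: step 9

Remark: the terpenoid carbons are numbered C1 (ArCH2) to C15 (CMe2–O) along the chain and C20 is the exocyclic methylene carbon on C3; "ArCH2" means [5-(methoxycarbonyl)-2-(triisopropylsilyloxy)phenyl]methyl. The L-fructose-derived enantiomer of the Shi ketone is assumed to be at hand (made from L-sorbose).

Step 1
Reactants: 1 methyl 4-hydroxy-3-methylbenzoate
Product: 2 methyl 3-methyl-4-(triisopropylsilyloxy)benzoate
Conditions: iPr3SiCl, imidazole, DMF, 23 °C
Reagents that add atoms: chlorotriisopropylsilane, CC(C)[Si](Cl)(C(C)C)C(C)C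
Why: Imidazole-promoted O-silylation of a phenol is routine and gives a bulky silyl ether that should survive the enolate, silyl triflate, palladium and titanium chemistry ahead.

Step 2
Reactants: 2 methyl 3-methyl-4-(triisopropylsilyloxy)benzoate
Product: 3 methyl 3-(bromomethyl)-4-(triisopropylsilyloxy)benzoate
Conditions: NBS (1 equiv), AIBN (cat.), PhCF3, 80 °C
Reagents that add atoms: N-bromosuccinimide, O=C1CCC(=O)N1Br
Why: Wohl–Ziegler radical bromination should take a benzylic hydrogen, the weakest C–H bond of 2, and stop at the monobromide with one equivalent of NBS.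

Step 3
Reactants: 3 methyl 3-(bromomethyl)-4-(triisopropylsilyloxy)benzoate, 4 allyl acetoacetate
Product: 5 allyl 2-(ArCH2)-3-oxobutanoate (racemic)
Conditions: K2CO3, acetone, 50 °C (4 in threefold excess)
Reagents that add atoms: none
Why: C-alkylation of the acetoacetate enolate by a benzylic bromide (SN2) is classical, the excess of 4 suppresses double alkylation, and the racemic stereocentre formed is destroyed later.

Step 4
Reactants: 5 allyl 2-(ArCH2)-3-oxobutanoate
Product: 7 1-allyloxy-2-(ArCH2)-1,3-bis(trimethylsilyloxy)buta-1,3-diene, via mono-silyl enol ether 6 (not isolated)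
Conditions: Me3SiOTf (2.3 equiv), Et3N, Et2O, 0 °C; used crude
Reagents that add atoms: trimethylsilyl trifluoromethanesulfonate, C[Si](C)(C)OS(=O)(=O)C(F)(F)F
Why: Twofold soft enolization (amine plus silyl triflate) converts a β-keto ester first into its 3-silyloxy enoate and then into the 1,3-bis(silyloxy)-1,3-diene (Chan-type diene), the neutral equivalent of the acetoacetate dianion.

Step 5
Reactants: 8 (2E,6E)-farnesol
Product: 9 (2R,3R)-2,3-epoxyfarnesol
Conditions: Ti(OiPr)4, D-(−)-diethyl tartrate, t-BuOOH, 4 Å molecular sieves, CH2Cl2, −20 °C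
Reagents that add atoms: tert-butyl hydroperoxide, CC(C)(C)OO
Why: Sharpless asymmetric epoxidation acts only on the allylic alcohol olefin, and the D-tartrate ligand delivers oxygen to the face that gives the (2R,3R) epoxide (C6 and C7 of the target).

Step 6
Reactants: 9 (2R,3R)-2,3-epoxyfarnesol
Product: 10 (2S,3R,6E)-2-bromo-3,7,11-trimethyldodeca-6,10-diene-1,3-diol
Conditions: Li2NiBr4, THF, 0 → 23 °C
Reagents that add atoms: dilithium tetrabromonickelate, [Li+].[Li+].[Ni+2].[Br-].[Br-].[Br-].[Br-]
Why: Nucleophilic epoxide opening by soft bromide (SN2) should occur with inversion at the secondary carbon C2, because C3 is tertiary and closed to backside attack; this sets the future C6–Br stereocentre and leaves the C3–O bond untouched (anti bromohydrin).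

Step 7
Reactants: 10 (2S,3R,6E)-2-bromo-3,7,11-trimethyldodeca-6,10-diene-1,3-diol
Product: 11 (2R,3R,6E)-2-bromo-1-iodo-3,7,11-trimethyldodeca-6,10-dien-3-ol
Conditions: I2, PPh3, imidazole, CH2Cl2, 0 °C, dark
Reagents that add atoms: iodine, II
Why: Appel-type iodination converts only the primary alcohol (the tertiary one is too hindered to form the oxyphosphonium salt) and gives the primary iodide that silver will later abstract.

Step 8
Reactants: 11 (2R,3R,6E)-2-bromo-1-iodo-3,7,11-trimethyldodeca-6,10-dien-3-ol
Product: 12 (2R,3R,6E)-2-bromo-1-iodo-3,7,11-trimethyldodeca-6,10-dien-3-yl trifluoroacetate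
Conditions: (CF3CO)2O, pyridine, CH2Cl2, −20 → 0 °C; used directly
Reagents that add atoms: trifluoroacetic anhydride, O=C(OC(=O)C(F)(F)F)C(F)(F)F
Why: Trifluoroacetic anhydride acylates even tertiary alcohols without touching the C–O stereocentre, which installs anti to bromine a nucleofuge whose carbonyl oxygen is too weakly basic to act as a neighbouring group.

Step 9
Reactants: 7 1-allyloxy-2-(ArCH2)-1,3-bis(trimethylsilyloxy)buta-1,3-diene, 12 (2R,3R,6E)-2-bromo-1-iodo-3,7,11-trimethyldodeca-6,10-dien-3-yl trifluoroacetate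
Product: 14 allyl (6S,7S)-6-bromo-2-(ArCH2)-7-methyl-7-[(3E)-4,8-dimethylnona-3,7-dienyl]-3-oxocyclohexane-2-carboxylate (ring atoms C2–C7, both C2 epimers), via C4-alkylated silyl enol ether 13 (not isolated)
Conditions: AgOTf (1.05 equiv), 2,6-di-tert-butyl-4-methylpyridine, CH2Cl2, −78 °C, then −78 → 0 °C; aq. NaHCO3
Reagents that add atoms: none
Why: Proposed new method: AgOTf abstracts iodide from C5 of 12 at −78 °C with anchimeric help from the C6 bromine, and the terminal carbon C4 of diene 7 (the most nucleophilic site of a vinylogous silyl ketene acetal) opens the resulting C5/C6 bromonium ion at the unhindered primary carbon, which returns bromine to C6 and releases Me3SiOTf and silyl enol ether 13; on warming, this Me3SiOTf ionizes the tertiary trifluoroacetate, the anti bromine bridges again (C6/C7 bromonium ion), and the enol ether carbon C2 attacks C7 to give the cyclohexanone. The closest known reaction types are the formal [3+3] cyclization of 1,3-bis(silyloxy)-1,3-dienes with 1,3-dielectrophiles and the stereospecific cation–olefin cyclization of bromonium ions generated from enantiopure β-bromo tertiary esters or halides; new is that one bromine atom relays the positive charge to both ends of a saturated C5–C6–C7 unit. The one ring closed is the cyclohexanone (C2–C7 bond), formed by 6-endo opening of the bromonium ion at its tertiary carbon through a chair in which the enol ether C2=C3 is endocyclic. C6 keeps the configuration set in step 6 because its C–Br bond is never broken, C7 is formed with net retention (two inversions, so C2 enters anti to bromine on the face the trifluoroacetate left), and the quaternary C2 forms as a mixture that step 10 erases. The step needs C4 to react before C2 and C5 before C7: the diene fixes the order of the nucleophiles (terminal carbon first), orthogonal activation fixes the order of the electrophiles (halophilic silver for the carbon–iodine bond in the cold, oxophilic Me3SiOTf only after the first bond is made), and attack at C6 is blocked by the adjacent fully substituted, acyloxy-bearing C7. The hindered pyridine removes triflic acid so that the two distal trisubstituted olefins are not protonated.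

Step 10
Reactants: 14 allyl (6S,7S)-6-bromo-2-(ArCH2)-7-methyl-7-[(3E)-4,8-dimethylnona-3,7-dienyl]-3-oxocyclohexane-2-carboxylate
Product: 16 (2S,6S,7S)-6-bromo-2-(ArCH2)-7-methyl-7-[(3E)-4,8-dimethylnona-3,7-dienyl]cyclohexan-3-one, via β-keto acid 15 (not isolated)
Conditions: Pd(PPh3)4 (5 mol %), morpholine, THF, 23 °C
Reagents that add atoms: none
Why: Tsuji–Trost-type deallylation (zerovalent palladium ionizes the allyl ester, morpholine takes the allyl group) is followed by spontaneous decarboxylation of the β-keto acid; the enol is protonated at C2 anti to the axial C7 methyl group and the ketone can equilibrate, and both place the arylmethyl group equatorial (C2 configuration of the target).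

Step 11
Reactants: 16 (2S,6S,7S)-6-bromo-2-(ArCH2)-7-methyl-7-[(3E)-4,8-dimethylnona-3,7-dienyl]cyclohexan-3-one
Product: 17 methyl 3-{[(2R,6S,7S)-6-bromo-7-methyl-3-methylene-7-((3E)-4,8-dimethylnona-3,7-dienyl)cyclohex-2-yl]methyl}-4-(triisopropylsilyloxy)benzoate
Conditions: Zn, CH2Br2, TiCl4, THF–CH2Cl2, 0 → 23 °C
Reagents that add atoms: dibromomethane, BrCBr
Why: Lombardo methylenation uses a non-basic titanium–zinc methylene reagent that converts hindered, enolizable ketones into methylene compounds without epimerizing C2, without 1,3-elimination of the γ-bromide and without attacking esters.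

Step 12
Reactants: 17 methyl ester of the methylene compound
Product: 18 3-{[(2R,6S,7S)-6-bromo-7-methyl-3-methylene-7-((3E)-4,8-dimethylnona-3,7-dienyl)cyclohex-2-yl]methyl}-4-(triisopropylsilyloxy)benzoic acid
Conditions: Me3SnOH, ClCH2CH2Cl, 80 °C; dilute HCl work-up
Reagents that add atoms: trimethyltin hydroxide, C[Sn](C)(C)O
Why: Trimethyltin hydroxide cleaves methyl esters by acyl–oxygen cleavage under almost neutral conditions, so the aryl silyl ether, the neopentyl-type secondary bromide and the C2 stereocentre should survive.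

Step 13
Reactants: 18 diene acid
Product: 19 (10S,11S,14S)-10,11:14,15-bis-epoxide of acid 18
Conditions: L-fructose-derived ketone (enantiomer of the Shi ketone, 0.6 equiv), KHSO5 (as Oxone), K2CO3, Bu4NHSO4, MeCN–CH2(OMe)2/aq. Na2B4O7, 0 °C; work-up at pH 5
Reagents that add atoms: potassium peroxymonosulfate, [K+].[O-]S(=O)(=O)OO
Why: Shi epoxidation by a chiral dioxirane is fastest for trisubstituted olefins, so both chain olefins should react while the hindered 1,1-disubstituted exocyclic methylene is spared, and the chosen ketone enantiomer delivers oxygen to the same face of both olefins under catalyst control.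

Step 14
Reactants: 19 bis-epoxide acid
Product: 20 (2R,6S,7S,10R,11S,14R) seco acid with C10–Br/C11–OH and C14–Br/C15–OH bromohydrins
Conditions: Li2NiBr4, Li2CO3, THF, 0 → 23 °C; aq. NaH2PO4
Reagents that add atoms: dilithium tetrabromonickelate, [Li+].[Li+].[Ni+2].[Br-].[Br-].[Br-].[Br-]
Why: As in step 6, SN2 opening of each trisubstituted epoxide by bromide at its secondary carbon (C10 and C14) with inversion gives the two anti bromohydrins with tertiary alcohols at C11 and C15, while Li2CO3 keeps the acid as its carboxylate so that no acid-catalysed opening at the tertiary carbons intervenes.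

Step 15
Reactants: 20 seco acid
Product: 22 O-triisopropylsilyl bromophycolide H, via mixed anhydride 21 (not isolated)
Conditions: 2,4,6-Cl3C6H2COCl, Et3N, THF, 23 °C; then slow addition to DMAP, toluene, 80 °C (1 mM)
Reagents that add atoms: none
Why: Yamaguchi macrolactonization (mixed anhydride, then acyl transfer by DMAP under high dilution) should close the 16-membered ring at the C15 hydroxyl, the less hindered of the two tertiary alcohols (two methyl groups), in preference to the 12-membered ring at C11; no stereocentre is touched.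

Step 16
Reactants: 22 O-triisopropylsilyl bromophycolide H
Product: 23 bromophycolide H
Conditions: Bu4NF, AcOH, THF, 0 °C
Reagents that add atoms: none
Why: Fluoride cleaves the aryl silyl ether (a phenoxide is a good leaving group from silicon), and buffering with acetic acid keeps the medium from closing the bromohydrins to epoxides or opening the lactone.

**Compound list**
1 | methyl 4-hydroxy-3-methylbenzoate | COC(=O)c1ccc(O)c(C)c1 | starting material
2 | methyl 3-methyl-4-(triisopropylsilyloxy)benzoate | COC(=O)c1ccc(O[Si](C(C)C)(C(C)C)C(C)C)c(C)c1 | intermediate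
3 | methyl 3-(bromomethyl)-4-(triisopropylsilyloxy)benzoate | COC(=O)c1ccc(O[Si](C(C)C)(C(C)C)C(C)C)c(CBr)c1 | intermediate
4 | allyl acetoacetate (prop-2-enyl 3-oxobutanoate) | CC(=O)CC(=O)OCC=C | starting material
5 | allyl 2-{[5-(methoxycarbonyl)-2-(triisopropylsilyloxy)phenyl]methyl}-3-oxobutanoate (racemic) | CC(=O)C(Cc1cc(C(=O)OC)ccc1O[Si](C(C)C)(C(C)C)C(C)C)C(=O)OCC=C | intermediate
6 | allyl 2-(ArCH2)-3-(trimethylsilyloxy)but-2-enoate (mono-silyl enol ether, not isolated) | CC(O[Si](C)(C)C)=C(Cc1cc(C(=O)OC)ccc1O[Si](C(C)C)(C(C)C)C(C)C)C(=O)OCC=C | intermediate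
7 | 1-allyloxy-2-(ArCH2)-1,3-bis(trimethylsilyloxy)buta-1,3-diene (Chan-type diene; ketene acetal geometry not defined) | C=C(O[Si](C)(C)C)C(Cc1cc(C(=O)OC)ccc1O[Si](C(C)C)(C(C)C)C(C)C)=C(OCC=C)O[Si](C)(C)C | intermediate
8 | (2E,6E)-farnesol | CC(C)=CCC/C(C)=C/CC/C(C)=C/CO | starting material
9 | (2R,3R)-2,3-epoxyfarnesol | OC[C@H]1O[C@]1(C)CC/C=C(\C)CCC=C(C)C | intermediate
10 | (2S,3R,6E)-2-bromo-3,7,11-trimethyldodeca-6,10-diene-1,3-diol | OC[C@H](Br)[C@](C)(O)CC/C=C(\C)CCC=C(C)C | intermediate
11 | (2R,3R,6E)-2-bromo-1-iodo-3,7,11-trimethyldodeca-6,10-dien-3-ol | IC[C@H](Br)[C@](C)(O)CC/C=C(\C)CCC=C(C)C | intermediate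
12 | (2R,3R,6E)-2-bromo-1-iodo-3,7,11-trimethyldodeca-6,10-dien-3-yl trifluoroacetate | IC[C@H](Br)[C@](C)(OC(=O)C(F)(F)F)CC/C=C(\C)CCC=C(C)C | intermediate
13 | allyl (6S,7R,10E)-6-bromo-2-(ArCH2)-7,11,15-trimethyl-7-(trifluoroacetoxy)-3-(trimethylsilyloxy)hexadeca-2,10,14-trienoate (not isolated) | C=CCOC(=O)C(Cc1cc(C(=O)OC)ccc1O[Si](C(C)C)(C(C)C)C(C)C)=C(O[Si](C)(C)C)CC[C@H](Br)[C@](C)(OC(=O)C(F)(F)F)CC/C=C(\C)CCC=C(C)C | intermediate
14 | allyl (6S,7S)-6-bromo-2-(ArCH2)-7-methyl-7-[(3E)-4,8-dimethylnona-3,7-dienyl]-3-oxocyclohexane-2-carboxylate (C2 not defined) | O=C1CC[C@H](Br)[C@@](C)(CC/C=C(\C)CCC=C(C)C)C1(Cc1cc(C(=O)OC)ccc1O[Si](C(C)C)(C(C)C)C(C)C)C(=O)OCC=C | intermediate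
15 | β-keto acid of 14 (not isolated) | O=C1CC[C@H](Br)[C@@](C)(CC/C=C(\C)CCC=C(C)C)C1(Cc1cc(C(=O)OC)ccc1O[Si](C(C)C)(C(C)C)C(C)C)C(=O)O | intermediate
16 | (2S,6S,7S)-6-bromo-2-(ArCH2)-7-methyl-7-[(3E)-4,8-dimethylnona-3,7-dienyl]cyclohexan-3-one | O=C1CC[C@H](Br)[C@@](C)(CC/C=C(\C)CCC=C(C)C)[C@@H]1Cc1cc(C(=O)OC)ccc1O[Si](C(C)C)(C(C)C)C(C)C | intermediate
17 | methyl 3-{[(2R,6S,7S)-6-bromo-7-methyl-3-methylene-7-((3E)-4,8-dimethylnona-3,7-dienyl)cyclohex-2-yl]methyl}-4-(triisopropylsilyloxy)benzoate | C=C1CC[C@H](Br)[C@@](C)(CC/C=C(\C)CCC=C(C)C)[C@@H]1Cc1cc(C(=O)OC)ccc1O[Si](C(C)C)(C(C)C)C(C)C | intermediate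
18 | the corresponding benzoic acid | C=C1CC[C@H](Br)[C@@](C)(CC/C=C(\C)CCC=C(C)C)[C@@H]1Cc1cc(C(=O)O)ccc1O[Si](C(C)C)(C(C)C)C(C)C | intermediate
19 | (2R,6S,7S,10S,11S,14S)-10,11:14,15-bis-epoxide of 18 | C=C1CC[C@H](Br)[C@@](C)(CC[C@@H]2O[C@@]2(C)CC[C@@H]2OC2(C)C)[C@@H]1Cc1cc(C(=O)O)ccc1O[Si](C(C)C)(C(C)C)C(C)C | intermediate
20 | (2R,6S,7S,10R,11S,14R)-6,10,14-tribromo-11,15-dihydroxy seco acid | C=C1CC[C@H](Br)[C@@](C)(CC[C@@H](Br)[C@@](C)(O)CC[C@@H](Br)C(C)(C)O)[C@@H]1Cc1cc(C(=O)O)ccc1O[Si](C(C)C)(C(C)C)C(C)C | intermediate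
21 | mixed anhydride of 20 with 2,4,6-trichlorobenzoic acid (not isolated) | C=C1CC[C@H](Br)[C@@](C)(CC[C@@H](Br)[C@@](C)(O)CC[C@@H](Br)C(C)(C)O)[C@@H]1Cc1cc(C(=O)OC(=O)c2c(Cl)cc(Cl)cc2Cl)ccc1O[Si](C(C)C)(C(C)C)C(C)C | intermediate
22 | O-triisopropylsilyl bromophycolide H | C=C1CC[C@H](Br)[C@@]2(C)CC[C@@H](Br)[C@@](C)(O)CC[C@@H](Br)C(C)(C)OC(=O)c3ccc(O[Si](C(C)C)(C(C)C)C(C)C)c(c3)C[C@H]12 | intermediate
23 | bromophycolide H (2R,6S,7S,10R,11S,14R) | C=C1CC[C@H](Br)[C@@]2(C)CC[C@@H](Br)[C@@](C)(O)CC[C@@H](Br)C(C)(C)OC(=O)c3ccc(O)c(c3)C[C@H]12 | target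

**Totals**
Total step count: 16. Longest linear sequence: 12 steps (8 → 23 through steps 5–16; the arene branch 1 → 23 through steps 1–4 and 9–16 is equally long).

**Steps most likely to fail**

Step 9. The tertiary trifluoroacetate may ionize before the first C–C bond is complete, so that the diene terminus attacks C7. The first bromonium ion may be opened at C6. Silver may abstract the secondary bromide with iodine participation (halogen exchange at C6). O-alkylation or proton loss from either bromonium ion may compete. The fallback makes the two bonds in separate operations by known chemistry. It sets out from epoxy alcohol 9 and β-keto ester 5 and returns to the route at silyl enol ether 13. Compound 9 is converted (I2, PPh3, imidazole) into (2S,3R,6E)-2,3-epoxy-1-iodo-3,7,11-trimethyldodeca-6,10-diene F1. The dianion of 5 (2 equiv LiN(iPr)2, THF, −78 °C) is alkylated at its terminal carbon by F1 to give allyl (6R,7R,10E)-6,7-epoxy-2-(ArCH2)-7,11,15-trimethyl-3-oxohexadeca-10,14-dienoate F2. Li2NiBr4 opens the trisubstituted epoxide at the secondary carbon to give the (6S,7R) bromohydrin F3. (CF3CO)2O and pyridine give the tertiary trifluoroacetate F4. Me3SiOTf and Et3N at −78 °C silylate the β-keto ester to 13, which on warming with Me3SiOTf cyclizes to 14 as in the second stage of step 9 (a bromonium cation–olefin cyclization ended by an enol ether).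

Step 15. Acylation of the hindered tertiary carbinol may be so slow that intermolecular esterification and oligomerization take over. The C11 hydroxyl may be acylated instead (12-membered ring). The amine bases at 80 °C may close a bromohydrin to an epoxide. The fallback forms the C15–O bond by O-alkylation of the acid instead of O-acylation of the alcohol. It sets out from seco acid 20 and returns at 22. (CF3CO)2O and pyridine convert both tertiary alcohols into trifluoroacetates, giving the bis(trifluoroacetate) F5 (the mixed carboxylic anhydride is hydrolysed on work-up). In (CF3)2CHOH–CH2Cl2 with 2,6-lutidine at high dilution the C15 ester ionizes with bromine participation, and the carboxylic acid captures the C14/C15 bromonium ion at the tertiary carbon with retention at C14 (a bromolactonization through a preformed enantiopure bromonium ion). This gives the C11-O-trifluoroacetyl lactone F6; ionization at C11 has no productive partner and should revert by ion-pair return. NaHCO3 in MeOH then removes the remaining trifluoroacetate to give 22.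

Step 6. Bromide may enter at the tertiary C3 if lithium assists C–O cleavage, or the epoxide may migrate along the chain before opening, which would scramble C6. The fallback sets the same two centres by halogenation of the olefin instead of epoxide opening. It sets out from farnesol 8 and returns at diol 10. Titanium-mediated catalytic enantioselective bromochlorination of the allylic alcohol (NBS, ClTi(OiPr)3, chiral tridentate Schiff-base ligand, hexanes, −20 °C) gives (2S,3R,6E)-2-bromo-3-chloro-3,7,11-trimethyldodeca-6,10-dien-1-ol F7, with bromine at C2 and chlorine at C3 added anti. Ag2CO3 in aqueous acetone then replaces the tertiary chloride by hydroxyl with retention through the bromonium ion and gives 10.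

Further compounds
F1 | step 9 | (2S,3R,6E)-2,3-epoxy-1-iodo-3,7,11-trimethyldodeca-6,10-diene | IC[C@H]1O[C@]1(C)CC/C=C(\C)CCC=C(C)C
F2 | step 9 | allyl (6R,7R,10E)-6,7-epoxy-2-(ArCH2)-7,11,15-trimethyl-3-oxohexadeca-10,14-dienoate | C=CCOC(=O)C(Cc1cc(C(=O)OC)ccc1O[Si](C(C)C)(C(C)C)C(C)C)C(=O)CC[C@H]1O[C@]1(C)CC/C=C(\C)CCC=C(C)C
F3 | step 9 | allyl (6S,7R,10E)-6-bromo-7-hydroxy-2-(ArCH2)-7,11,15-trimethyl-3-oxohexadeca-10,14-dienoate | C=CCOC(=O)C(Cc1cc(C(=O)OC)ccc1O[Si](C(C)C)(C(C)C)C(C)C)C(=O)CC[C@H](Br)[C@](C)(O)CC/C=C(\C)CCC=C(C)C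
F4 | step 9 | allyl (6S,7R,10E)-6-bromo-2-(ArCH2)-7,11,15-trimethyl-3-oxo-7-(trifluoroacetoxy)hexadeca-10,14-dienoate | C=CCOC(=O)C(Cc1cc(C(=O)OC)ccc1O[Si](C(C)C)(C(C)C)C(C)C)C(=O)CC[C@H](Br)[C@](C)(OC(=O)C(F)(F)F)CC/C=C(\C)CCC=C(C)C
F5 | step 15 | 11,15-bis(trifluoroacetate) of seco acid 20 | C=C1CC[C@H](Br)[C@@](C)(CC[C@@H](Br)[C@@](C)(OC(=O)C(F)(F)F)CC[C@@H](Br)C(C)(C)OC(=O)C(F)(F)F)[C@@H]1Cc1cc(C(=O)O)ccc1O[Si](C(C)C)(C(C)C)C(C)C
F6 | step 15 | 11-O-trifluoroacetyl derivative of lactone 22 | C=C1CC[C@H](Br)[C@@]2(C)CC[C@@H](Br)[C@@](C)(OC(=O)C(F)(F)F)CC[C@@H](Br)C(C)(C)OC(=O)c3ccc(O[Si](C(C)C)(C(C)C)C(C)C)c(c3)C[C@H]12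
F7 | step 6 | (2S,3R,6E)-2-bromo-3-chloro-3,7,11-trimethyldodeca-6,10-dien-1-ol | OC[C@H](Br)[C@](C)(Cl)CC/C=C(\C)CCC=C(C)C
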